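**Retrosynthetic overview**
1. The target, a mirror-symmetric 2,3-trans-3,4-cis-4,5-trans oxolane, comes from its tetra-O-benzyl ether by hydrogenolysis.
2. Both aryl–C2/C5 bonds are cut together. One oxolane-2,5-dicarboxylic acid core and two arylzinc units are joined in the penultimate step by a double nickel-catalysed decarboxylative arylation.
3. The core diacid comes from C=C cleavage of exo,exo-2,3-bis(acetoxymethyl)-7-oxanorbornene, which comes from reduction and acetylation of the exo furan/maleic anhydride adduct.
4. The arylzinc comes from catechol by O-benzylation, para-bromination, and Br/Li exchange followed by transmetalation to zinc.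
5. Ring order: the oxolane is the only ring made. It closes in the Diels–Alder step (C2–C3 and C4–C5 bonds) inside the bicycle and is released by the alkene cleavage. The arene rings come from catechol.

Assumption: the drawn (2R,3S,4R,5S) compound has a mirror plane through O1 and the C3–C4 midpoint (meso, identical with its mirror image), so only the relative configuration needs control, and all core intermediates are meso as well.

**Route**

Step 1
Reactants: 1 catechol (benzene-1,2-diol)
Product: 2 1,2-bis(benzyloxy)benzene
Conditions: BnBr (2.3 equiv), K2CO3 (3 equiv), DMF, 60 °C, N2, 12 h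
Reagents that add atoms: benzyl bromide BrCc1ccccc1
Why: Williamson ether synthesis (SN2 of both phenoxides on benzyl bromide) masks the catechol as ethers that tolerate BuLi, zinc and nickel chemistry and can be removed under neutral conditions at the end; no stereocenter is involved.

Step 2
Reactants: 2 1,2-bis(benzyloxy)benzene
Product: 3 4-bromo-1,2-bis(benzyloxy)benzene
Conditions: NBS (1.05 equiv), MeCN, 0 °C to rt, dark
Reagents that add atoms: N-bromosuccinimide O=C1CCC(=O)N1Br
Why: Electrophilic aromatic bromination attacks the dialkoxy ring, which is far more electron-rich than the benzyl rings, at the unhindered position para to one OBn (C4 and C5 are equivalent), so a single monobromide forms.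

Step 3
Reactants: 3 4-bromo-1,2-bis(benzyloxy)benzene
Product: 5 [3,4-bis(benzyloxy)phenyl]zinc chloride (titrated THF stock solution), via aryllithium 4 (not isolated)
Conditions: n-BuLi (1.05 equiv), THF, −78 °C, 30 min; ZnCl2 (1.1 equiv, THF), −78 °C to rt
Reagents that add atoms: n-butyllithium [Li]CCCC (lithium, found in 4 only); zinc chloride Cl[Zn]Cl
Why: Bromine–lithium exchange followed by transmetalation to zinc gives a mild aryl nucleophile that leaves acetates and activated esters alone until nickel mediates the coupling; no stereocenter is involved.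

Step 4
Reactants: 6 furan; 7 maleic anhydride
Product: 8 exo-3a,4,7,7a-tetrahydro-4,7-epoxy-2-benzofuran-1,3-dione (meso; 3aR,4S,7R,7aS)
Conditions: Et2O, rt, 48 h (adduct crystallises)
Reagents that add atoms: none
Why: In this reversible Diels–Alder [4+2] cycloaddition the thermodynamic exo adduct crystallises; suprafacial addition keeps the two dienophile carbons cis (future C3/C4), and the exo geometry places their substituents anti to the two-carbon bridge (future C2/C5 substituents), which fixes the trans,cis,trans pattern.

Step 5
Reactants: 8 exo anhydride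
Product: 9 exo,exo-7-oxabicyclo[2.2.1]hept-5-ene-2,3-diyldimethanol (meso; 1R,2R,3S,4S)
Conditions: LiAlH4 (2 equiv), THF, 0 °C to rt; Na2SO4·10H2O quench, hot THF extraction
Reagents that add atoms: none
Why: Hydride reduction of the cyclic anhydride gives the 1,4-diol without touching the isolated alkene or any stereocenter, and working at or below room temperature avoids the retro-Diels–Alder reaction.

Step 6
Reactants: 9 exo,exo-diol
Product: 10 exo,exo-7-oxabicyclo[2.2.1]hept-5-ene-2,3-diylbis(methylene) diacetate (meso; 1R,2R,3S,4S)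
Conditions: Ac2O (3 equiv), pyridine (4 equiv), DMAP (5 mol %), CH2Cl2, 0 °C to rt
Reagents that add atoms: acetic anhydride CC(=O)OC(C)=O
Why: DMAP-catalysed O-acylation installs the two acetates of the target early, while no phenol is present, so no chemoselectivity problem arises later; the stereocenters are untouched.

Step 7
Reactants: 10 diacetate
Product: 12 (2R,3S,4R,5S)-3,4-bis(acetoxymethyl)oxolane-2,5-dicarboxylic acid (meso), via dialdehyde 11 (not isolated)
Conditions: RuCl3·xH2O (3 mol %), NaIO4 (4.5 equiv), MeCN/EtOAc/H2O, 0 °C to rt; NaCl-saturated EtOAc extraction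
Reagents that add atoms: sodium periodate [Na+].[O-]I(=O)(=O)=O (oxygen, passed on through RuO4); water O (aldehyde hydrate)
Why: RuO4-catalysed oxidative cleavage (Sharpless conditions) of the strained cis-alkene opens the bicycle to the monocyclic oxolane, whose two carboxyl groups stay cis to each other and trans to the neighbouring CH2OAc groups because no ring bond is broken.

Step 8
Reactants: 12 meso-diacid; 5 [3,4-bis(benzyloxy)phenyl]zinc chloride (6 equiv)
Product: 14 [(2R,3S,4R,5S)-2,5-bis[3,4-bis(benzyloxy)phenyl]oxolane-3,4-diyl]bis(methylene) diacetate (meso), via bis(phthalimidoyl) diester 13 (not isolated)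
Conditions: (a) N-hydroxyphthalimide (2.2 equiv), iPrN=C=NiPr (2.2 equiv), DMAP (10 mol %), CH2Cl2, rt, 3 h, evaporate; (b) 5 in THF, NiCl2(dme) (40 mol %), 4,4′-di-tert-butyl-2,2′-bipyridine (80 mol %), DMF/THF, rt, 16 h; sat. aq NH4Cl
Reagents that add atoms: N-hydroxyphthalimide O=C1c2ccccc2C(=O)N1O (its atoms are found in 13 only)
Why: Carbodiimide esterification is followed by a nickel-catalysed decarboxylative Negishi-type arylation of the redox-active esters, in which each ester loses CO2 after single-electron reduction and the resulting 2-oxolanyl radical is arylated through aryl-nickel on the face anti to the adjacent CH2OAc (both CH2OAc groups block the other face), so both aryl groups end up trans to their neighbours and cis to each other, which is also the thermodynamically preferred arrangement.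

Step 9
Reactants: 14 tetrabenzyl ether
Product: 15 [(2R,3S,4R,5S)-2,5-bis(3,4-dihydroxyphenyl)oxolane-3,4-diyl]bis(methylene) diacetate (target, meso)
Conditions: H2 (1 atm), 10% Pd/C, EtOAc/THF, rt, stopped at full O-debenzylation; filtered under argon
Reagents that add atoms: none
Why: Catalytic hydrogenolysis cleaves the four unhindered primary benzyl aryl ethers much faster than the hindered secondary ring C–O bonds and proceeds under neutral conditions, so the acetates and all four stereocenters survive.

**Compound list**
1 | catechol | Oc1ccccc1O | starting material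
2 | 1,2-bis(benzyloxy)benzene | c1ccc(COc2ccccc2OCc2ccccc2)cc1 | intermediate
3 | 4-bromo-1,2-bis(benzyloxy)benzene | Brc1ccc(OCc2ccccc2)c(OCc2ccccc2)c1 | intermediate
4 | [3,4-bis(benzyloxy)phenyl]lithium (not isolated) | [Li]c1ccc(OCc2ccccc2)c(OCc2ccccc2)c1 | intermediate
5 | [3,4-bis(benzyloxy)phenyl]zinc chloride | Cl[Zn]c1ccc(OCc2ccccc2)c(OCc2ccccc2)c1 | intermediate
6 | furan | c1ccoc1 | starting material
7 | maleic anhydride | O=C1C=CC(=O)O1 | starting material
8 | exo furan–maleic anhydride adduct (meso) | O=C3OC(=O)[C@@H]1[C@H]3[C@H]2C=C[C@@H]1O2 | intermediate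
9 | exo,exo-7-oxabicyclo[2.2.1]hept-5-ene-2,3-diyldimethanol (meso) | OC[C@@H]1[C@H](CO)[C@H]2C=C[C@@H]1O2 | intermediate
10 | exo,exo-diacetate of 9 (meso) | CC(=O)OC[C@@H]1[C@H](COC(C)=O)[C@H]2C=C[C@@H]1O2 | intermediate
11 | (2R,3S,4R,5S)-3,4-bis(acetoxymethyl)oxolane-2,5-dicarbaldehyde (not isolated) | CC(=O)OC[C@@H]1[C@H](COC(C)=O)[C@@H](C=O)O[C@H]1C=O | intermediate
12 | (2R,3S,4R,5S)-3,4-bis(acetoxymethyl)oxolane-2,5-dicarboxylic acid | CC(=O)OC[C@@H]1[C@H](COC(C)=O)[C@@H](C(=O)O)O[C@H]1C(=O)O | intermediate
13 | bis(1,3-dioxoisoindolin-2-yl) ester of 12 (not isolated) | CC(=O)OC[C@@H]1[C@H](COC(C)=O)[C@@H](C(=O)ON2C(=O)c3ccccc3C2=O)O[C@H]1C(=O)ON1C(=O)c2ccccc2C1=O | intermediate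
14 | tetra-O-benzyl ether of the target | CC(=O)OC[C@@H]1[C@H](COC(C)=O)[C@@H](c2ccc(OCc3ccccc3)c(OCc3ccccc3)c2)O[C@H]1c1ccc(OCc2ccccc2)c(OCc2ccccc2)c1 | intermediate
15 | CNP0416169.1 | CC(=O)OC[C@@H]1[C@H](COC(C)=O)[C@@H](c2ccc(O)c(O)c2)O[C@H]1c1ccc(O)c(O)c1 | target

**Counts**
Total step count: 9.
Longest linear sequence: 6 (steps 4, 5, 6, 7, 8, 9). The aryl branch (steps 1–3) joins at step 8.

**Steps most likely to fail**

Step 8 is the riskiest. Two C–C bonds must form in one pot from a labile alpha-oxy activated diester. Aryl homocoupling, protodecarboxylation or ring fragmentation of the second radical can lower the yield. A minor C2/C5 epimer can be equilibrated into 14 with catalytic CF3CO2H in CH2Cl2, because the electron-rich benzylic C–O bonds ionise reversibly. The fallback replaces the radical coupling with a polar one; it sets out from 12 and comes back at 14.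
- Oxidative decarboxylation of 12 with Pb(OAc)4 and pyridine in THF/benzene gives the 3,4-cis-3,4-bis(acetoxymethyl)oxolane-2,5-diyl diacetate F1 as an anomer mixture.
- BF3·OEt2 in CH2Cl2 (−40 to 0 °C) ionises F1 to oxocarbenium ions. These undergo Friedel–Crafts C-arylation by arene 2 (3 equiv) para to an OBn group.
- Attack occurs anti to the neighbouring CH2OAc and under thermodynamic control, giving 14.

Step 9 is next. The ring C–O bonds are also benzylic and could be hydrogenolysed, and the free bis-catechol is sensitive to air. The fallback avoids any reductive end step by using fluoride-labile protection; it sets out from 1 and comes back at 15.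
- Catechol 1 is brominated (NBS, HBF4·OEt2, MeCN, −30 °C) to 4-bromocatechol F2.
- F2 is silylated (TBSCl, imidazole, DMF) to 4-bromo-1,2-bis(tert-butyldimethylsilyloxy)benzene F3.
- F3 is converted with n-BuLi through the aryllithium F4 and ZnCl2 into the arylzinc chloride F5.
- F5 is coupled with 13 (made from 12 as in step 8) to the tetrasilyl ether F6.
- Et3N·3HF in THF at rt then frees the catechols without touching the acetates and gives 15.

Step 7 is third. RuO4 can over-oxidise ether C–H bonds, and the very polar diacid is hard to recover. The fallback splits the cleavage into mild separate stages; it sets out from 10 and comes back at 12.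
- Exo-selective dihydroxylation (K2OsO4·2H2O cat., NMO, acetone/H2O) gives the exo,exo-5,6-diol F7.
- NaIO4 in THF/H2O cleaves F7 to dialdehyde 11, which is now isolated.
- Pinnick oxidation (NaClO2, NaH2PO4, 2-methyl-2-butene, t-BuOH/H2O) gives 12.

**Further compounds**
F1 | step 8 | 3,4-cis-3,4-bis(acetoxymethyl)oxolane-2,5-diyl diacetate (anomer mixture) | CC(=O)OC[C@@H]1[C@H](COC(C)=O)C(OC(C)=O)OC1OC(C)=O
F2 | step 9 | 4-bromocatechol | Oc1ccc(Br)cc1O
F3 | step 9 | 4-bromo-1,2-bis(tert-butyldimethylsilyloxy)benzene | CC(C)(C)[Si](C)(C)Oc1ccc(Br)cc1O[Si](C)(C)C(C)(C)C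
F4 | step 9 | [3,4-bis(tert-butyldimethylsilyloxy)phenyl]lithium | [Li]c1ccc(O[Si](C)(C)C(C)(C)C)c(O[Si](C)(C)C(C)(C)C)c1
F5 | step 9 | [3,4-bis(tert-butyldimethylsilyloxy)phenyl]zinc chloride | Cl[Zn]c1ccc(O[Si](C)(C)C(C)(C)C)c(O[Si](C)(C)C(C)(C)C)c1
F6 | step 9 | [(2R,3S,4R,5S)-2,5-bis[3,4-bis(tert-butyldimethylsilyloxy)phenyl]oxolane-3,4-diyl]bis(methylene) diacetate | CC(=O)OC[C@@H]1[C@H](COC(C)=O)[C@@H](c2ccc(O[Si](C)(C)C(C)(C)C)c(O[Si](C)(C)C(C)(C)C)c2)O[C@H]1c1ccc(O[Si](C)(C)C(C)(C)C)c(O[Si](C)(C)C(C)(C)C)c1
F7 | step 7 | exo,exo-5,6-dihydroxy-7-oxabicyclo[2.2.1]heptane-exo,exo-2,3-diylbis(methylene) diacetate (meso) | CC(=O)OC[C@@H]1[C@H](COC(C)=O)[C@H]2[C@H](O)[C@H](O)[C@@H]1O2
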